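## Retrosynthetic overview
1. Target ⇒ tris-MOM ether of the (2S)-flavanone, with acidic MOM removal as the last step. The only stereocentre, C2, is secured on this protected flavanone by catalytic kinetic resolution of the racemate.
2. Ring C is the only ring that has to be built, since rings A and B are bought as aromatics. It is opened at O1–C2, which is an intramolecular oxa-Michael addition of a 2'-hydroxychalcone.
3. Key C–C disconnection at C2–C3 (the chalcone C=C): Claisen–Schmidt aldol condensation of a ring A methyl ketone with a ring B aldehyde.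
4. Each prenyl group ⇒ C-allyl group (cross-metathesis with 2-methyl-2-butene) ⇒ O-allyl ether (aromatic Claisen rearrangement) of phloroacetophenone or vanillin.

Assumption: the stereocentre in the given SMILES is read as C2 with S configuration. Prenyl means 3-methylbut-2-en-1-yl, and simple bought reagents (allyl bromide, MOMCl, 2-methyl-2-butene) carry no compound number.

## Route

Step 1
Reactants: 1 2,4,6-trihydroxyacetophenone
Product: 2 1-[2-hydroxy-4,6-bis(allyloxy)phenyl]ethanone
Conditions: allyl bromide (2.1 equiv), K2CO3 (2.2 equiv), acetone, reflux, 8 h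
Reagents that add atoms: allyl bromide C=CCBr
Why: Williamson ether synthesis in which K2CO3 alkylates the non-chelated phenols, while the OH hydrogen-bonded to the acetyl C=O reacts far more slowly and stays free when only 2.1 equiv of allyl bromide are offered.

Step 2
Reactants: 2 1-[2-hydroxy-4,6-bis(allyloxy)phenyl]ethanone
Product: 4 1-(3,5-diallyl-2,4,6-trihydroxyphenyl)ethanone, via mono-rearranged allyl phenol 3 (not isolated)
Conditions: PhNEt2, 200 °C, Ar, 4 h
Reagents that add atoms: none
Why: Double aromatic Claisen rearrangement ([3,3]-sigmatropic shift, then re-aromatisation) in which both allyl groups can only end on the two free ring carbons C3 and C5, so all pathways converge on the symmetric diallyl phenol.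

Step 3
Reactants: 4 1-(3,5-diallyl-2,4,6-trihydroxyphenyl)ethanone
Product: 5 1-[3,5-diallyl-2-hydroxy-4,6-bis(methoxymethoxy)phenyl]ethanone
Conditions: MOMCl (2.2 equiv), DIPEA (3 equiv), CH2Cl2, 0 °C to rt
Reagents that add atoms: chloromethyl methyl ether (MOMCl) COCCl
Why: Acetal protection by O-alkylation with the hard electrophile MOMCl takes the 4-OH and one of the two equivalent ortho-OH groups, and the remaining OH is shut down by its hydrogen bond to the ketone, which leaves exactly the phenol needed later for ring C.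

Step 4
Reactants: 5 1-[3,5-diallyl-2-hydroxy-4,6-bis(methoxymethoxy)phenyl]ethanone
Product: 6 1-[2-hydroxy-4,6-bis(methoxymethoxy)-3,5-diprenylphenyl]ethanone
Conditions: 2-methyl-2-butene (excess)/CH2Cl2, second-generation Grubbs catalyst RuCl2(=CHPh)(PCy3)(H2IMes) (5 mol %), 40 °C, sealed tube
Reagents that add atoms: 2-methyl-2-butene CC=C(C)C
Why: Olefin cross-metathesis in which each terminal allyl C=C exchanges its CH2 terminus for the isopropylidene unit of the excess 2-methyl-2-butene, volatile propene drives the reaction, and the trisubstituted prenyl product is no longer a good substrate.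

Step 5
Reactants: 7 vanillin (4-hydroxy-3-methoxybenzaldehyde)
Product: 8 4-(allyloxy)-3-methoxybenzaldehyde
Conditions: allyl bromide (1.2 equiv), K2CO3 (1.5 equiv), acetone, reflux
Reagents that add atoms: allyl bromide C=CCBr
Why: Williamson ether synthesis on the single acidic phenol, with the non-enolisable aldehyde inert to carbonate.

Step 6
Reactants: 8 4-(allyloxy)-3-methoxybenzaldehyde
Product: 9 3-allyl-4-hydroxy-5-methoxybenzaldehyde (5-allylvanillin)
Conditions: neat, 200 °C, Ar, 4 h
Reagents that add atoms: none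
Why: Aromatic Claisen rearrangement in which one ortho position carries OMe, so the [3,3]-shift delivers the allyl group to the only free ortho carbon and re-aromatisation returns the phenol.

Step 7
Reactants: 9 3-allyl-4-hydroxy-5-methoxybenzaldehyde
Product: 10 3-allyl-5-methoxy-4-(methoxymethoxy)benzaldehyde
Conditions: MOMCl (1.5 equiv), DIPEA (2 equiv), CH2Cl2, 0 °C to rt
Reagents that add atoms: chloromethyl methyl ether (MOMCl) COCCl
Why: MOM acetal protection of the phenol, which would otherwise form a deactivating phenoxide in the basic aldol step, using an electrophile small enough for the doubly ortho-substituted OH.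

Step 8
Reactants: 10 3-allyl-5-methoxy-4-(methoxymethoxy)benzaldehyde
Product: 11 3-methoxy-4-(methoxymethoxy)-5-prenylbenzaldehyde
Conditions: 2-methyl-2-butene (excess)/CH2Cl2, second-generation Grubbs catalyst RuCl2(=CHPh)(PCy3)(H2IMes) (3 mol %), 40 °C, sealed tube
Reagents that add atoms: 2-methyl-2-butene CC=C(C)C
Why: Olefin cross-metathesis of the terminal allyl group with excess 2-methyl-2-butene, driven by loss of propene and tolerant of the aldehyde and the acetal.

Step 9
Reactants: 6 1-[2-hydroxy-4,6-bis(methoxymethoxy)-3,5-diprenylphenyl]ethanone; 11 3-methoxy-4-(methoxymethoxy)-5-prenylbenzaldehyde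
Product: 13 (E)-1-[2-hydroxy-4,6-bis(methoxymethoxy)-3,5-diprenylphenyl]-3-[3-methoxy-4-(methoxymethoxy)-5-prenylphenyl]prop-2-en-1-one, via racemic aldol adduct 12 (not isolated)
Conditions: KOH (10 equiv), EtOH/H2O (4:1), 0 °C to rt, Ar, 48 h; cold AcOH to pH 6
Reagents that add atoms: none
Why: Claisen–Schmidt crossed aldol condensation in which 6 is the only enolisable partner and 11 the only aldehyde, so the methyl-ketone enolate adds to the aldehyde and E1cB loss of water from 12 gives the conjugated E-enone, with MOM acetals and prenyl groups inert to hydroxide.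

Step 10
Reactants: 13 (E)-chalcone
Product: 14 rac-5,7-bis(methoxymethoxy)-2-[3-methoxy-4-(methoxymethoxy)-5-prenylphenyl]-6,8-diprenylchroman-4-one
Conditions: NaOAc (10 equiv), EtOH, reflux, 24–48 h
Reagents that add atoms: none
Why: Intramolecular oxa-Michael addition (6-endo-trig chalcone–flavanone isomerisation) in which the free 2'-phenol adds to the enone β-carbon under mild acetate catalysis, the ortho-OMOM group twists the chalcone out of conjugation and so favours the closed form, and C2 is created as a racemate that is resolved in step 11.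

Step 11
Reactants: 14 rac-tris-MOM flavanone
Product: 15 (2S)-5,7-bis(methoxymethoxy)-2-[3-methoxy-4-(methoxymethoxy)-5-prenylphenyl]-6,8-diprenylchroman-4-one
Conditions: Cp*RhCl[(R,R)-TsDPEN] (1 mol %), HCO2H/Et3N (5:2), EtOAc, rt to 40 °C, to about 53 % conversion (chiral HPLC control); SiO2 separation
Reagents that add atoms: none
Why: Kinetic resolution by Noyori–Ikariya asymmetric transfer hydrogenation, in which the (R,R)-catalyst imposes the 4R carbinol configuration, which matches the substrate's own preference for the 2,4-cis alcohol only in the (2R)-ketone, so that enantiomer is reduced away and the (2S)-ketone is recovered in high ee just beyond 50 % conversion without C2, the alkenes or the acetals being touched.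

Step 12
Reactants: 15 (2S)-tris-MOM flavanone
Product: 16 (2S)-5,7-dihydroxy-2-(4-hydroxy-3-methoxy-5-prenylphenyl)-6,8-diprenylchroman-4-one (target)
Conditions: conc. aq HCl in MeOH (about 1 M), 40 °C, 2–4 h, TLC control; base-free work-up
Reagents that add atoms: none
Why: Acid-catalysed transacetalisation of the three aryl MOM acetals to methanol is faster than protonation of the trisubstituted alkenes at 40 °C, and the flavanone C2 epimerises essentially only by base-induced ring opening, so the prenyl groups and the 2S centre survive.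

## Compound list
1 | 2,4,6-trihydroxyacetophenone | CC(=O)c1c(O)cc(O)cc1O | starting material
2 | 1-[2-hydroxy-4,6-bis(allyloxy)phenyl]ethanone | CC(=O)c1c(O)cc(OCC=C)cc1OCC=C | intermediate
3 | 1-[3-allyl-4-(allyloxy)-2,6-dihydroxyphenyl]ethanone (mono-rearranged allyl phenol) | CC(=O)c1c(O)cc(OCC=C)c(CC=C)c1O | intermediate
4 | 1-(3,5-diallyl-2,4,6-trihydroxyphenyl)ethanone | CC(=O)c1c(O)c(CC=C)c(O)c(CC=C)c1O | intermediate
5 | 1-[3,5-diallyl-2-hydroxy-4,6-bis(methoxymethoxy)phenyl]ethanone | CC(=O)c1c(O)c(CC=C)c(OCOC)c(CC=C)c1OCOC | intermediate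
6 | 1-[2-hydroxy-4,6-bis(methoxymethoxy)-3,5-diprenylphenyl]ethanone | CC(=O)c1c(O)c(CC=C(C)C)c(OCOC)c(CC=C(C)C)c1OCOC | intermediate
7 | vanillin | COc1cc(C=O)ccc1O | starting material
8 | 4-(allyloxy)-3-methoxybenzaldehyde | COc1cc(C=O)ccc1OCC=C | intermediate
9 | 3-allyl-4-hydroxy-5-methoxybenzaldehyde | COc1cc(C=O)cc(CC=C)c1O | intermediate
10 | 3-allyl-5-methoxy-4-(methoxymethoxy)benzaldehyde | COc1cc(C=O)cc(CC=C)c1OCOC | intermediate
11 | 3-methoxy-4-(methoxymethoxy)-5-prenylbenzaldehyde | COc1cc(C=O)cc(CC=C(C)C)c1OCOC | intermediate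
12 | racemic 3-hydroxy-1-[2-hydroxy-4,6-bis(methoxymethoxy)-3,5-diprenylphenyl]-3-[3-methoxy-4-(methoxymethoxy)-5-prenylphenyl]propan-1-one (aldol adduct) | COc1cc(C(O)CC(=O)c2c(O)c(CC=C(C)C)c(OCOC)c(CC=C(C)C)c2OCOC)cc(CC=C(C)C)c1OCOC | intermediate
13 | (E)-1-[2-hydroxy-4,6-bis(methoxymethoxy)-3,5-diprenylphenyl]-3-[3-methoxy-4-(methoxymethoxy)-5-prenylphenyl]prop-2-en-1-one | COc1cc(/C=C/C(=O)c2c(O)c(CC=C(C)C)c(OCOC)c(CC=C(C)C)c2OCOC)cc(CC=C(C)C)c1OCOC | intermediate
14 | rac-5,7-bis(methoxymethoxy)-2-[3-methoxy-4-(methoxymethoxy)-5-prenylphenyl]-6,8-diprenylchroman-4-one | COc1cc(C2CC(=O)c3c(OCOC)c(CC=C(C)C)c(OCOC)c(CC=C(C)C)c3O2)cc(CC=C(C)C)c1OCOC | intermediate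
15 | (2S)-5,7-bis(methoxymethoxy)-2-[3-methoxy-4-(methoxymethoxy)-5-prenylphenyl]-6,8-diprenylchroman-4-one | COc1cc([C@@H]2CC(=O)c3c(OCOC)c(CC=C(C)C)c(OCOC)c(CC=C(C)C)c3O2)cc(CC=C(C)C)c1OCOC | intermediate
16 | (2S)-5,7-dihydroxy-2-(4-hydroxy-3-methoxy-5-prenylphenyl)-6,8-diprenylchroman-4-one (CNP0235424.1) | COc1cc([C@@H]2CC(=O)c3c(O)c(CC=C(C)C)c(O)c(CC=C(C)C)c3O2)cc(CC=C(C)C)c1O | target

## Step count and risks
Total step count: 12. Longest linear sequence: 8 steps (steps 1–4 or 5–8, followed by steps 9–12).

**First risk, step 2.** The double Claisen rearrangement at 200 °C acts on an electron-rich polyphenol. The second shift may stay incomplete, or the o-allylphenols may cyclise to dihydrobenzofurans. The fallback sets out from 1 and drops the allyl detour. Direct double C-alkylation of the phloroglucinol nucleus with prenyl bromide (2.0 equiv) in aqueous KOH at 0 °C gives 1-(2,4,6-trihydroxy-3,5-diprenylphenyl)ethanone F1. The yield is modest after chromatographic removal of mono- and over-alkylated material. Bis-MOM protection under the conditions of step 3 brings it back to the route at 6.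

**Second risk, step 11.** The C4 carbonyl is flanked by the 5-OMOM group, so it may be reduced too slowly or with too small a rate difference between the enantiomers. The fallback sets out from 14 and separates the enantiomers physically. Preparative chiral SFC or HPLC on an amylose tris(3,5-dimethylphenylcarbamate) phase gives one fraction that is 15, where the route is rejoined. The other fraction is (2R)-5,7-bis(methoxymethoxy)-2-[3-methoxy-4-(methoxymethoxy)-5-prenylphenyl]-6,8-diprenylchroman-4-one F2. It is racemised back to 14 through chalcone 13 with NaOAc in refluxing EtOH and recycled.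

**Third risk, step 12.** Acid acts on three prenyl groups that each sit ortho to a liberated phenol. This can cause cyclisation to 2,2-dimethylchromans or addition of methanol. The fallback sets out from 5 and 10 and moves the acid step ahead of prenyl installation.
- Claisen–Schmidt condensation (KOH, EtOH/H2O, rt) gives (E)-1-[3,5-diallyl-2-hydroxy-4,6-bis(methoxymethoxy)phenyl]-3-[3-allyl-5-methoxy-4-(methoxymethoxy)phenyl]prop-2-en-1-one F3.
- NaOAc in refluxing EtOH closes it to rac-6,8-diallyl-2-[3-allyl-5-methoxy-4-(methoxymethoxy)phenyl]-5,7-bis(methoxymethoxy)chroman-4-one F4.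
- The transfer-hydrogenation resolution of step 11 leaves (2S)-6,8-diallyl-2-[3-allyl-5-methoxy-4-(methoxymethoxy)phenyl]-5,7-bis(methoxymethoxy)chroman-4-one F5. It forms beside (2R,4R)-6,8-diallyl-2-[3-allyl-5-methoxy-4-(methoxymethoxy)phenyl]-5,7-bis(methoxymethoxy)chroman-4-ol F6.
- HCl in MeOH, to which monosubstituted alkenes are indifferent, gives (2S)-6,8-diallyl-2-(3-allyl-4-hydroxy-5-methoxyphenyl)-5,7-dihydroxychroman-4-one F7.
- A final neutral triple cross-metathesis comes back to the route at 16. It uses 2-methyl-2-butene and the second-generation Grubbs catalyst RuCl2(=CHPh)(PCy3)(H2IMes) at 10 mol % in CH2Cl2 at 40 °C.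

Further compounds
F1 | step 2 | 1-(2,4,6-trihydroxy-3,5-diprenylphenyl)ethanone | CC(=O)c1c(O)c(CC=C(C)C)c(O)c(CC=C(C)C)c1O
F2 | step 11 | (2R)-5,7-bis(methoxymethoxy)-2-[3-methoxy-4-(methoxymethoxy)-5-prenylphenyl]-6,8-diprenylchroman-4-one | COc1cc([C@H]2CC(=O)c3c(OCOC)c(CC=C(C)C)c(OCOC)c(CC=C(C)C)c3O2)cc(CC=C(C)C)c1OCOC
F3 | step 12 | (E)-1-[3,5-diallyl-2-hydroxy-4,6-bis(methoxymethoxy)phenyl]-3-[3-allyl-5-methoxy-4-(methoxymethoxy)phenyl]prop-2-en-1-one | COc1cc(/C=C/C(=O)c2c(O)c(CC=C)c(OCOC)c(CC=C)c2OCOC)cc(CC=C)c1OCOC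
F4 | step 12 | rac-6,8-diallyl-2-[3-allyl-5-methoxy-4-(methoxymethoxy)phenyl]-5,7-bis(methoxymethoxy)chroman-4-one | COc1cc(C2CC(=O)c3c(OCOC)c(CC=C)c(OCOC)c(CC=C)c3O2)cc(CC=C)c1OCOC
F5 | step 12 | (2S)-6,8-diallyl-2-[3-allyl-5-methoxy-4-(methoxymethoxy)phenyl]-5,7-bis(methoxymethoxy)chroman-4-one | COc1cc([C@@H]2CC(=O)c3c(OCOC)c(CC=C)c(OCOC)c(CC=C)c3O2)cc(CC=C)c1OCOC
F6 | step 12 | (2R,4R)-6,8-diallyl-2-[3-allyl-5-methoxy-4-(methoxymethoxy)phenyl]-5,7-bis(methoxymethoxy)chroman-4-ol | COc1cc([C@H]2C[C@@H](O)c3c(OCOC)c(CC=C)c(OCOC)c(CC=C)c3O2)cc(CC=C)c1OCOC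
F7 | step 12 | (2S)-6,8-diallyl-2-(3-allyl-4-hydroxy-5-methoxyphenyl)-5,7-dihydroxychroman-4-one | COc1cc([C@@H]2CC(=O)c3c(O)c(CC=C)c(O)c(CC=C)c3O2)cc(CC=C)c1O
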